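I started from the late readings at 5.00 h and 10.0 h, where target was falling in both runs.

| flask | starting material | first nucleophile | second nucleophile | remark | time |
|---|---|---|---|---|---|
| Friday's | 0.27 M | 1.5 equiv | 1 equiv | run made earlier |  |
| Wednesday's | 0.60 M | 1.5 equiv | 1 equiv | run made earlier |  |
| flask | 0.40 M | 1.50 equiv | 1.00 equiv |  | 10 h |
- Friday's (time / h: target / %): 0.133: 31.6; 0.333: 46.9; 0.667: 50.6; 1.33: 48.5; 2.50: 46.1; 5.00: 40.1; 10.0: 32.0
- Wednesday's (time / h: target / %): 0.133: 40.5; 0.333: 51.3; 0.667: 52.3; 1.33: 48.0; 2.50: 42.5; 5.00: 32.5; 10.0: 21.2

(each reading ± 0.5 percentage points)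
1. time up to 10 h at which target stands highest
2. the amount of target, in percent of the starting material charged, at that time
- the numbers in the tables scatter with a standard deviation of 0.5 percentage points

1. Late end: the logarithmic slope of target between those times, per molar of charged [starting material], was 0.167 /M/h in Friday's run and 0.142 /M/h in Wednesday's. Their mean is my fade constant, the pseudo-first-order loss of target per molar charged: 0.155 /M/h.

2. At 0.40 M, the flask should therefore fade at 0.0619 /h.

3. Run back to time zero, the late lines start at 50.3% and 49.8%, mean 50.0%.

4. Early end: the first readings, set against the readings at 0.667 h, gave rise constants of 7.36 /h and 11.2 /h. The geometric middle of the two runs' charges is 0.402 M, close to the flask's 0.40 M, so I took 9.08 /h.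

5. Join: the rise slows to the fade at 0.549 h, where the late line gives 48.4%.

6. That height lies below both peak readings, so I replaced it with their mean, 51.4%, and committed to that and 0.549 h.

The forecast gave 0.6 h (0.45 h to 0.8 h) and 51.8% (50.8% to 52.8%), noting: “The peak is broad and its time is poorly defined”.

The flask peaked at 0.577 h with 52.0%, and both forecast numbers held.

    second nucleophile + intermediate → other capture product (k = 3.10 /M/min)
    first nucleophile + target → over-reaction product (k = 0.00380 /M/min)
    intermediate → side product (k = 0.200 /min)
    first nucleophile + intermediate → target (k = 3.00 /M/min)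
    starting material ⇌ intermediate (K = 0.140, k = 0.230 /min)

On this flask, the fade constant and 50.0% give 26.9% at 10 h, and the flask held 26.9%. The neighbouring flask had 1.6 M of starting material at the same equivalents and reached 51.8%. The same reckoning gives it a fade of 0.248 /h and 4.19% of target at 10.0 h; that flask held 7.63%.

The readings are calculated for an exercise, and the scatter is random.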